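**Strategy.** The butyrolactone ring is unravelled at C7–C11 (eudesmane numbering: C6 carries the ring acetoxy group, C7 and C8 are the ring-fusion carbons, C11 is the α-methylene carbon, C12 the carbonyl). The key step exploits that C7 sits between the oxygenated carbons C6 and C8 of the cyclohexene ring: with C6 as a ketone, C7 becomes a silyl enol ether nucleophile that attacks a gold-activated propargyl ether on O8 (5-exo-dig). One operation closes the O–C8–C7–C11–C12 ring, installs the exocyclic methylene and fixes the cis fusion. The precursor is a monocyclic 2-silyloxycyclohexa-1,3-diene propargyl ether built from (S)-citronellal, (R)-epichlorohydrin and two dithianes; C12 oxidation and convex-face C6 reduction follow.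

Key step: step 8

Remark on the chemistry: the target SMILES is read as (3aR,4R,7aR) in the bicycle (C6 acetoxy group, C7–C11 bond and C8–O bond all on one face of the cyclohexene ring) and S at the side-chain stereocentre C4; the route is planned for this isomer.

Step 1
Reactants: 1 (S)-citronellal
Product: 2 2-[(2S)-2,6-dimethylhept-5-en-1-yl]-1,3-dithiane
Conditions: propane-1,3-dithiol, BF3·OEt2 (cat.), CH2Cl2, −20 °C
Reagents that add atoms: propane-1,3-dithiol, SCCCS
Why: Lewis-acid-catalysed dithioacetalisation turns the aldehyde carbon (future C6) into an acyl-anion equivalent (Corey–Seebach umpolung) without touching the remote stereocentre, the low temperature suppressing the carbonyl-ene cyclisation of citronellal.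

Step 2
Reactants: 3 2-methyl-1,3-dithiane; 4 (R)-epichlorohydrin
Product: 7 2-methyl-2-{[(2R)-oxiran-2-yl]methyl}-1,3-dithiane, via 2-lithio-2-methyl-1,3-dithiane 5 (not isolated), via lithium chlorohydrin alkoxide 6 (not isolated)
Conditions: n-BuLi, THF, −30 °C; then 4, −78 °C → rt
Reagents that add atoms: none
Why: Corey–Seebach alkylation in which the lithiodithiane opens the oxirane of 4 at its CH2 terminus and the chlorohydrin alkoxide then displaces chloride to form the new terminal epoxide, so the C–O stereocentre of 4 (future C8) is carried over unchanged.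

Step 3
Reactants: 2 2-[(2S)-2,6-dimethylhept-5-en-1-yl]-1,3-dithiane; 7 2-methyl-2-{[(2R)-oxiran-2-yl]methyl}-1,3-dithiane
Product: 9 (2R)-1-{2-[(2S)-2,6-dimethylhept-5-en-1-yl]-1,3-dithian-2-yl}-3-(2-methyl-1,3-dithian-2-yl)propan-2-ol, via lithiated dithiane 8 (not isolated)
Conditions: n-BuLi, THF, −30 °C; then 7, DMPU, −78 → 0 °C; H2O quench
Reagents that add atoms: none
Why: Corey–Seebach epoxide opening in which lithiated 2 attacks the unsubstituted epoxide carbon (SN2 at CH2), forming the C6–C7 bond and releasing the C8 hydroxyl with its stereocentre untouched.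

Step 4
Reactants: 9 (2R)-1-{2-[(2S)-2,6-dimethylhept-5-en-1-yl]-1,3-dithian-2-yl}-3-(2-methyl-1,3-dithian-2-yl)propan-2-ol; 10 propargyl bromide
Product: 11 2-[(2S)-2,6-dimethylhept-5-en-1-yl]-2-[(2R)-3-(2-methyl-1,3-dithian-2-yl)-2-(prop-2-yn-1-yloxy)propyl]-1,3-dithiane
Conditions: NaH, Bu4NI (cat.), THF/DMF, 0 °C → rt
Reagents that add atoms: none
Why: Williamson etherification of the secondary alkoxide with the reactive propargylic bromide places the three-carbon unit (future C12, C11, C13) on O8, the dithianes being inert to NaH.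

Step 5
Reactants: 11 2-[(2S)-2,6-dimethylhept-5-en-1-yl]-2-[(2R)-3-(2-methyl-1,3-dithian-2-yl)-2-(prop-2-yn-1-yloxy)propyl]-1,3-dithiane
Product: 12 (4R,8S)-8,12-dimethyl-4-(prop-2-yn-1-yloxy)tridec-11-ene-2,6-dione
Conditions: MeI, CaCO3, MeCN/H2O (9:1), 45 °C
Reagents that add atoms: water, O
Why: S-methylation of both dithianes followed by CaCO3-buffered hydrolysis (dithioacetal cleavage) unmasks the 1,5-diketone under near-neutral conditions that spare the alkyne, the alkene and the β-alkoxy ketone.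

Step 6
Reactants: 12 (4R,8S)-8,12-dimethyl-4-(prop-2-yn-1-yloxy)tridec-11-ene-2,6-dione
Product: 13 (5R)-3-methyl-2-[(2S)-6-methylhept-5-en-2-yl]-5-(prop-2-yn-1-yloxy)cyclohex-2-en-1-one
Conditions: KOH (dilute), MeOH, 0 °C → rt
Reagents that add atoms: none
Why: Intramolecular aldol condensation of the 2,6-diketone, in which attack of C5 on the methyl ketone and dehydration should give the more substituted, thermodynamically preferred 2-alkyl-3-methylcyclohexenone, the cold dilute hydroxide being chosen to outrun E1cB loss of the C8 alkoxy group and to leave the propargyl ether unisomerised.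

Step 7
Reactants: 13 (5R)-3-methyl-2-[(2S)-6-methylhept-5-en-2-yl]-5-(prop-2-yn-1-yloxy)cyclohex-2-en-1-one
Product: 14 tert-butyl(dimethyl){[(3R)-5-methyl-6-[(2S)-6-methylhept-5-en-2-yl]-3-(prop-2-yn-1-yloxy)cyclohexa-1,5-dien-1-yl]oxy}silane
Conditions: TBSOTf, Et3N, CH2Cl2, −78 → 0 °C
Reagents that add atoms: tert-butyldimethylsilyl trifluoromethanesulfonate, CC(C)(C)[Si](C)(C)OS(=O)(=O)C(F)(F)F
Why: Soft enolisation (silyl triflate/amine) in which O-silylation of the enone and deprotonation at the α′ methylene C7 should give the cross-conjugated 2-silyloxy diene without a free enolate, so that β-elimination of the C8 ether and deprotonation of the alkyne are avoided.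

Step 8
Reactants: 14 tert-butyl(dimethyl){[(3R)-5-methyl-6-[(2S)-6-methylhept-5-en-2-yl]-3-(prop-2-yn-1-yloxy)cyclohexa-1,5-dien-1-yl]oxy}silane
Product: 15 (3aR,7aR)-6-methyl-3-methylidene-5-[(2S)-6-methylhept-5-en-2-yl]-2,3,7,7a-tetrahydro-1-benzofuran-4(3aH)-one
Conditions: Ph3PAuCl (5 mol %), AgBF4 (5 mol %), CH2Cl2/MeOH (10:1), rt → 40 °C
Reagents that add atoms: none
Why: Cationic monovalent gold π-activates the terminal alkyne and the silyl enol ether carbon C7 attacks the internal alkyne carbon C11 anti to gold; methanol then removes the silyl group from the oxocarbenium ion (restoring the C6 ketone) and protonates the vinyl–gold bond to leave the exocyclic methylene. The closest known reaction type is the gold-catalysed Conia-ene-type carbocyclisation of silyl enol ethers onto alkynes. The one ring closed is the five-membered O8–C12–C11–C7–C8 ring, in the 5-exo-dig mode. The new stereocentre C7 is controlled by the existing C8 stereocentre, because the three-atom O–CH2–C tether can reach C7 only from the face that carries O8, so only the cis-fused bicycle can form. The step needs 5-exo over 6-endo selectivity, secured by Markovnikov attack on a terminal alkyne held on a short tether, and attack by C7 and not by the diene terminus C10, secured because only C7 lies within reach of the alkyne; the mild, non-basic medium is chosen to keep the allylic C8–O bond intact.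

Step 9
Reactants: 15 (3aR,7aR)-6-methyl-3-methylidene-5-[(2S)-6-methylhept-5-en-2-yl]-2,3,7,7a-tetrahydro-1-benzofuran-4(3aH)-one
Product: 16 (3aR,7aR)-6-methyl-3-methylidene-5-[(2S)-6-methylhept-5-en-2-yl]-3a,7a-dihydro-1-benzofuran-2,4(3H,7H)-dione
Conditions: CrO3·2C5H5N (excess), CH2Cl2, rt
Reagents that add atoms: chromium trioxide–pyridine complex CrO3·2C5H5N, O=[Cr](=O)=O.c1ccncc1.c1ccncc1
Why: Allylic oxidation with the Collins reagent (hexavalent chromium), in which the O–CH2 group of the 3-methylidenetetrahydrofuran, activated by both the ether oxygen and the exocyclic alkene, is oxidised to the lactone carbonyl to give the α-methylene-γ-butyrolactone while the enone deactivates its own γ C–H bonds.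

Step 10
Reactants: 16 (3aR,7aR)-6-methyl-3-methylidene-5-[(2S)-6-methylhept-5-en-2-yl]-3a,7a-dihydro-1-benzofuran-2,4(3H,7H)-dione
Product: 17 (4S)-4-[(3aR,7aR)-6-methyl-3-methylidene-2,4-dioxo-2,3,3a,4,7,7a-hexahydro-1-benzofuran-5-yl]pentanal
Conditions: O3, CH2Cl2/MeOH, −78 °C (stopped at first excess); then Me2S, −78 °C → rt
Reagents that add atoms: ozone, [O-][O+]=O
Why: Ozonolysis with reductive work-up, in which ozone is titrated onto the only electron-rich alkene (the trisubstituted side-chain olefin), the enone and the α-methylene lactone being conjugated and electron-poor.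

Step 11
Reactants: 17 (4S)-4-[(3aR,7aR)-6-methyl-3-methylidene-2,4-dioxo-2,3,3a,4,7,7a-hexahydro-1-benzofuran-5-yl]pentanal
Product: 19 (3aS,4R,7aR)-4-hydroxy-5-[(2S)-5-hydroxypentan-2-yl]-6-methyl-3-methylidene-3a,4,7,7a-tetrahydro-1-benzofuran-2(3H)-one, via hydroxy enone 18 (not isolated)
Conditions: NaBH4 (0.3 equiv), MeOH/THF, −78 °C; then CeCl3·7H2O, NaBH4, −78 → −40 °C
Reagents that add atoms: none
Why: Borohydride reduction of the aldehyde at −78 °C followed by Luche 1,2-reduction of the enone, in which hydride should reach C6 from the convex face of the cis-fused bicycle, anti to the lactone ring, so that the new C6 hydroxyl is cis to the C7–C11 and C8–O bonds, the cerium-modified reagent at low temperature sparing the α-methylene lactone.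

Step 12
Reactants: 19 (3aS,4R,7aR)-4-hydroxy-5-[(2S)-5-hydroxypentan-2-yl]-6-methyl-3-methylidene-3a,4,7,7a-tetrahydro-1-benzofuran-2(3H)-one
Product: 20 1,6-O,O-diacetylbritannilactone
Conditions: Ac2O, pyridine, DMAP (cat.), CH2Cl2, 0 °C → rt
Reagents that add atoms: acetic anhydride, CC(=O)OC(C)=O
Why: DMAP-catalysed acylation (nucleophilic catalysis) esterifies the primary C1 and the allylic C6 hydroxyl without touching any stereocentre and should give the target.

**Compound list**

1 | (S)-citronellal, (3S)-3,7-dimethyloct-6-enal | O=CC[C@@H](C)CCC=C(C)C | starting material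
2 | 2-[(2S)-2,6-dimethylhept-5-en-1-yl]-1,3-dithiane | C1(C[C@@H](C)CCC=C(C)C)SCCCS1 | intermediate
3 | 2-methyl-1,3-dithiane | CC1SCCCS1 | starting material
4 | (R)-epichlorohydrin, (2R)-2-(chloromethyl)oxirane | ClC[C@H]1CO1 | starting material
5 | 2-lithio-2-methyl-1,3-dithiane (not isolated) | [Li]C1(C)SCCCS1 | intermediate
6 | lithium (2R)-1-chloro-3-(2-methyl-1,3-dithian-2-yl)propan-2-olate (not isolated) | CC1(C[C@@H]([O-])CCl)SCCCS1.[Li+] | intermediate
7 | 2-methyl-2-{[(2R)-oxiran-2-yl]methyl}-1,3-dithiane | CC1(C[C@@H]2CO2)SCCCS1 | intermediate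
8 | 2-lithio-2-[(2S)-2,6-dimethylhept-5-en-1-yl]-1,3-dithiane (not isolated) | [Li]C1(C[C@@H](C)CCC=C(C)C)SCCCS1 | intermediate
9 | (2R)-1-{2-[(2S)-2,6-dimethylhept-5-en-1-yl]-1,3-dithian-2-yl}-3-(2-methyl-1,3-dithian-2-yl)propan-2-ol | CC1(C[C@@H](O)CC2(C[C@@H](C)CCC=C(C)C)SCCCS2)SCCCS1 | intermediate
10 | propargyl bromide, 3-bromoprop-1-yne | BrCC#C | starting material
11 | 2-[(2S)-2,6-dimethylhept-5-en-1-yl]-2-[(2R)-3-(2-methyl-1,3-dithian-2-yl)-2-(prop-2-yn-1-yloxy)propyl]-1,3-dithiane | CC1(C[C@@H](OCC#C)CC2(C[C@@H](C)CCC=C(C)C)SCCCS2)SCCCS1 | intermediate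
12 | (4R,8S)-8,12-dimethyl-4-(prop-2-yn-1-yloxy)tridec-11-ene-2,6-dione | CC(=O)C[C@@H](OCC#C)CC(=O)C[C@@H](C)CCC=C(C)C | intermediate
13 | (5R)-3-methyl-2-[(2S)-6-methylhept-5-en-2-yl]-5-(prop-2-yn-1-yloxy)cyclohex-2-en-1-one | O=C1C[C@H](OCC#C)CC(C)=C1[C@@H](C)CCC=C(C)C | intermediate
14 | tert-butyl(dimethyl){[(3R)-5-methyl-6-[(2S)-6-methylhept-5-en-2-yl]-3-(prop-2-yn-1-yloxy)cyclohexa-1,5-dien-1-yl]oxy}silane | CC(C)(C)[Si](C)(C)OC1=C[C@H](OCC#C)CC(C)=C1[C@@H](C)CCC=C(C)C | intermediate
15 | (3aR,7aR)-6-methyl-3-methylidene-5-[(2S)-6-methylhept-5-en-2-yl]-2,3,7,7a-tetrahydro-1-benzofuran-4(3aH)-one (cis-fused) | C=C1CO[C@@H]2CC(C)=C([C@@H](C)CCC=C(C)C)C(=O)[C@H]12 | intermediate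
16 | (3aR,7aR)-6-methyl-3-methylidene-5-[(2S)-6-methylhept-5-en-2-yl]-3a,7a-dihydro-1-benzofuran-2,4(3H,7H)-dione | C=C1C(=O)O[C@@H]2CC(C)=C([C@@H](C)CCC=C(C)C)C(=O)[C@H]12 | intermediate
17 | (4S)-4-[(3aR,7aR)-6-methyl-3-methylidene-2,4-dioxo-2,3,3a,4,7,7a-hexahydro-1-benzofuran-5-yl]pentanal | C=C1C(=O)O[C@@H]2CC(C)=C([C@@H](C)CCC=O)C(=O)[C@H]12 | intermediate
18 | (3aR,7aR)-5-[(2S)-5-hydroxypentan-2-yl]-6-methyl-3-methylidene-3a,7a-dihydro-1-benzofuran-2,4(3H,7H)-dione (not isolated) | C=C1C(=O)O[C@@H]2CC(C)=C([C@@H](C)CCCO)C(=O)[C@H]12 | intermediate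
19 | (3aS,4R,7aR)-4-hydroxy-5-[(2S)-5-hydroxypentan-2-yl]-6-methyl-3-methylidene-3a,4,7,7a-tetrahydro-1-benzofuran-2(3H)-one | C=C1C(=O)O[C@@H]2CC(C)=C([C@@H](C)CCCO)[C@H](O)[C@H]12 | intermediate
20 | 1,6-O,O-diacetylbritannilactone, (4S)-4-[(3aR,4R,7aR)-4-(acetyloxy)-6-methyl-3-methylidene-2-oxo-2,3,3a,4,7,7a-hexahydro-1-benzofuran-5-yl]pentyl acetate | C=C1C(=O)O[C@@H]2CC(C)=C([C@@H](C)CCCOC(C)=O)[C@H](OC(C)=O)[C@H]12 | target

**Step count.** Total: 12 steps. Longest linear sequence: 11 steps (steps 1 and 3–12; step 2 prepares the epoxide branch).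

**Steps most likely to fail**

1. Step 8 (key step). What may go wrong: under the cationic gold/methanol conditions the silyl dienol ether may simply be protodesilylated back to the enone, or the allylic C8–O bond may ionise with aromatisation, before C7 reaches the alkyne. Fallback (tin-hydride radical cyclisation instead of π-acid catalysis; sets out from 14 and returns at 15): N-bromosuccinimide, THF, −78 °C should convert 14 into (5R)-6-bromo-3-methyl-2-[(2S)-6-methylhept-5-en-2-yl]-5-(prop-2-yn-1-yloxy)cyclohex-2-en-1-one F1 (bromine on C7; either epimer serves). Bu3SnH, AIBN (cat.), benzene, 80 °C with slow addition then generates the C7 α-keto radical, which should close 5-exo-dig onto the alkyne; reduction of the vinyl radical gives 15 with the same tether-enforced cis fusion.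

2. Step 6. What may go wrong: enolisation toward C7 or C9 can expel the C8 propargyloxy group (E1cB), and the aldol may close in the other direction (methyl carbon onto the C6 ketone) faster than the desired cyclodehydration. Fallback (aldol onto an aldehyde, then methyl addition and 1,3-carbonyl transposition; sets out from 2 and returns at 13): 1,3-dithiane (n-BuLi, THF) and (S)-epichlorohydrin should give 2-{[(2S)-oxiran-2-yl]methyl}-1,3-dithiane F2. Lithiated 2 (compound 8) opens it to (2S)-1-(1,3-dithian-2-yl)-3-{2-[(2S)-2,6-dimethylhept-5-en-1-yl]-1,3-dithian-2-yl}propan-2-ol F3, in which the citronellal carbon is now C10 and the unsubstituted dithiane masks a C6 aldehyde. NaH and propargyl bromide give 2-[(2S)-3-(1,3-dithian-2-yl)-2-(prop-2-yn-1-yloxy)propyl]-2-[(2S)-2,6-dimethylhept-5-en-1-yl]-1,3-dithiane F4, and MeI, CaCO3 in aqueous MeCN unmasks (3S,7S)-7,11-dimethyl-5-oxo-3-(prop-2-yn-1-yloxy)dodec-10-enal F5. KOH, MeOH, 0 °C closes the only possible six-membered aldol (C5 onto the C6 aldehyde, much faster than onto a ketone) to (5S)-2-[(2S)-6-methylhept-5-en-2-yl]-5-(prop-2-yn-1-yloxy)cyclohex-2-en-1-one F6. MeLi, CeCl3, THF, −78 °C adds 1,2 to give (5S)-1-methyl-2-[(2S)-6-methylhept-5-en-2-yl]-5-(prop-2-yn-1-yloxy)cyclohex-2-en-1-ol F7 (C1 epimers), and pyridinium chlorochromate, CH2Cl2 (Dauben–Michno oxidative transposition) should deliver 13.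

3. Step 9. What may go wrong: hexavalent chromium may attack other allylic C–H bonds (side-chain isopropylidene, ring CH2) or the base-sensitive keto lactone may degrade during the long exposure to the pyridine complex. Fallback (two-stage aerobic hydrogen-atom-transfer oxidation; sets out from 15 and returns at 16): N-hydroxyphthalimide (cat.), Co(OAc)2 (cat.), O2, MeCN, rt should give (3aR,7aR)-2-hydroperoxy-6-methyl-3-methylidene-5-[(2S)-6-methylhept-5-en-2-yl]-2,3,7,7a-tetrahydro-1-benzofuran-4(3aH)-one F8 (C2 epimers), the electrophilic phthalimide-N-oxyl radical selecting the hydridic C–H next to the ring oxygen. Ac2O, Et3N, CH2Cl2, 0 °C then dehydrates the hydroperoxide (Kornblum–DeLaMare-type elimination) to lactone 16.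

Further compounds
F1 | step 8 | (5R)-6-bromo-3-methyl-2-[(2S)-6-methylhept-5-en-2-yl]-5-(prop-2-yn-1-yloxy)cyclohex-2-en-1-one (C6 epimers) | O=C1C(Br)[C@H](OCC#C)CC(C)=C1[C@@H](C)CCC=C(C)C
F2 | step 6 | 2-{[(2S)-oxiran-2-yl]methyl}-1,3-dithiane | C1(C[C@H]2CO2)SCCCS1
F3 | step 6 | (2S)-1-(1,3-dithian-2-yl)-3-{2-[(2S)-2,6-dimethylhept-5-en-1-yl]-1,3-dithian-2-yl}propan-2-ol | C1(C[C@H](O)CC2(C[C@@H](C)CCC=C(C)C)SCCCS2)SCCCS1
F4 | step 6 | 2-[(2S)-3-(1,3-dithian-2-yl)-2-(prop-2-yn-1-yloxy)propyl]-2-[(2S)-2,6-dimethylhept-5-en-1-yl]-1,3-dithiane | C1(C[C@H](OCC#C)CC2(C[C@@H](C)CCC=C(C)C)SCCCS2)SCCCS1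
F5 | step 6 | (3S,7S)-7,11-dimethyl-5-oxo-3-(prop-2-yn-1-yloxy)dodec-10-enal | O=CC[C@H](OCC#C)CC(=O)C[C@@H](C)CCC=C(C)C
F6 | step 6 | (5S)-2-[(2S)-6-methylhept-5-en-2-yl]-5-(prop-2-yn-1-yloxy)cyclohex-2-en-1-one | O=C1C[C@@H](OCC#C)CC=C1[C@@H](C)CCC=C(C)C
F7 | step 6 | (5S)-1-methyl-2-[(2S)-6-methylhept-5-en-2-yl]-5-(prop-2-yn-1-yloxy)cyclohex-2-en-1-ol (C1 epimers) | CC1(O)C[C@@H](OCC#C)CC=C1[C@@H](C)CCC=C(C)C
F8 | step 9 | (3aR,7aR)-2-hydroperoxy-6-methyl-3-methylidene-5-[(2S)-6-methylhept-5-en-2-yl]-2,3,7,7a-tetrahydro-1-benzofuran-4(3aH)-one (C2 epimers) | C=C1C(OO)O[C@@H]2CC(C)=C([C@@H](C)CCC=C(C)C)C(=O)[C@H]12
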